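**Retrosynthetic overview**
The target is an achiral flavone whose ring A (C4a, C5, C6, C7, C8, C8a) bears no hydrogen and has oxygen on four neighbouring carbons, C5–C8; these four carbons are taken intact from dimethyl squarate.
Target 21 ⇐ hydrogenolysis of bis(benzyl) ether 20 ⇐ double O-methylation of 5,8-hydroquinone 19.
Ring A and the C8–C8a bond of 19 ⇐ thermal ring expansion of the 4-hydroxy-4-(4-oxopyran-3-yl)cyclobutenone 16 (ring A is made last).
16 ⇐ dimethyl squarate + 3-magnesiated 6-aryl-4-pyranone from iodide 13; ring C of 13 ⇐ hetero-Diels–Alder of aldehyde 8 with Danishefsky's diene, C5 iodination, dehydrogenation.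
Ring B aldehyde 8 ⇐ isovanillin by benzylation, Baeyer–Villiger oxidation, benzylation and Vilsmeier formylation.

Key step: step 9

Remark: the target has no stereocentre, so no stereocontrol is needed; the stereocentres of 10, 11, 12, 16 and 18 are used racemic and are all destroyed on the way.

**Step 1**
Reactants: 1 isovanillin (3-hydroxy-4-methoxybenzaldehyde); 2 benzyl bromide
Product: 3 3-(benzyloxy)-4-methoxybenzaldehyde
Conditions: K2CO3, DMF, rt → 60 °C
Reagents that add atoms: none
Why: Williamson etherification of the only phenol by SN2 on benzyl bromide; the aldehyde is inert to carbonate.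

**Step 2**
Reactants: 3 3-(benzyloxy)-4-methoxybenzaldehyde
Product: 5 3-(benzyloxy)-4-methoxyphenol, via aryl formate 4 (not isolated)
Conditions: mCPBA, CH2Cl2, rt; then K2CO3 (cat.), MeOH, rt
Reagents that add atoms: meta-chloroperoxybenzoic acid (mCPBA), OOC(=O)c1cccc(Cl)c1
Why: Baeyer–Villiger (Dakin-type) oxidation, in which the electron-rich aryl group with its para methoxy group migrates in preference to hydrogen, and mild methanolysis of the aryl formate should release the phenol without touching the benzyl ether.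

**Step 3**
Reactants: 5 3-(benzyloxy)-4-methoxyphenol; 2 benzyl bromide
Product: 6 2,4-bis(benzyloxy)-1-methoxybenzene
Conditions: K2CO3, DMF, 60 °C
Reagents that add atoms: none
Why: Williamson etherification of the new phenol.

**Step 4**
Reactants: 6 2,4-bis(benzyloxy)-1-methoxybenzene
Product: 8 2,4-bis(benzyloxy)-5-methoxybenzaldehyde, via aryl iminium chloride 7 (not isolated)
Conditions: POCl3, DMF, 0 → 70 °C; then H2O, rt
Reagents that add atoms: N,N-dimethylformamide, CN(C)C=O; water, O
Why: Vilsmeier–Haack formylation should go to the one ring carbon that is ortho to one benzyloxy group and para to the other, as 1,2,4-trimethoxybenzene gives 2,4,5-trimethoxybenzaldehyde; the carbon between the two benzyloxy groups is hindered and the carbon next to OMe is activated by one oxygen only.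

**Step 5**
Reactants: 8 2,4-bis(benzyloxy)-5-methoxybenzaldehyde; 9 Danishefsky's diene ((E)-1-methoxy-3-(trimethylsilyloxy)buta-1,3-diene)
Product: 11 2-[2,4-bis(benzyloxy)-5-methoxyphenyl]-2,3-dihydro-4H-pyran-4-one (racemic), via silyl enol ether cycloadduct 10 (not isolated)
Conditions: ZnCl2, THF, rt; then TFA, CH2Cl2, 0 °C
Reagents that add atoms: none
Why: Lewis-acid-promoted hetero-Diels–Alder cyclocondensation of the aldehyde C=O with the electron-rich diene, after which acid cleaves the silyl enol ether and eliminates methanol; the C2 stereocentre forms racemic and is removed in step 7.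

**Step 6**
Reactants: 11 2-[2,4-bis(benzyloxy)-5-methoxyphenyl]-2,3-dihydro-4H-pyran-4-one
Product: 12 2-[2,4-bis(benzyloxy)-5-methoxyphenyl]-5-iodo-2,3-dihydro-4H-pyran-4-one (racemic)
Conditions: I2, pyridine, CH2Cl2, 0 °C → rt
Reagents that add atoms: iodine, II
Why: Johnson-type α-iodination of a β-alkoxy enone; C5 is the nucleophilic α-carbon and the only enone α-position at this oxidation level, which fixes the iodine next to the O–CH= carbon before the second ring double bond exists.

**Step 7**
Reactants: 12 2-[2,4-bis(benzyloxy)-5-methoxyphenyl]-5-iodo-2,3-dihydro-4H-pyran-4-one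
Product: 13 2-[2,4-bis(benzyloxy)-5-methoxyphenyl]-5-iodo-4H-pyran-4-one
Conditions: DDQ, 1,4-dioxane, 90 °C
Reagents that add atoms: none
Why: DDQ dehydrogenation of the flavanone-to-flavone type, by hydride abstraction from the C2–H that is benzylic to a trialkoxyaryl ring and α to the ring oxygen, then loss of a C3 proton; aryl benzyl ethers and the vinylic iodide should be inert.

**Step 8**
Reactants: 13 2-[2,4-bis(benzyloxy)-5-methoxyphenyl]-5-iodo-4H-pyran-4-one; 14 dimethyl squarate (3,4-dimethoxycyclobut-3-ene-1,2-dione)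
Product: 16 4-{6-[2,4-bis(benzyloxy)-5-methoxyphenyl]-4-oxo-4H-pyran-3-yl}-4-hydroxy-2,3-dimethoxycyclobut-2-en-1-one (racemic), via pyranonylmagnesium chloride 15 (not isolated)
Conditions: iPrMgCl·LiCl, THF, −40 °C; then 14, THF, −78 → −20 °C; aq. NH4Cl
Reagents that add atoms: none
Why: Iodine–magnesium exchange on an α-iodo vinylogous ester (as with 3-iodochromones) should outrun addition of the reagent to the weakly electrophilic pyranone, and the alkenyl Grignard adds 1,2 to one squarate carbonyl, the standard entry to 4-substituted 4-hydroxycyclobutenones; the carbinol centre is racemic and vanishes in step 9.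

**Step 9**
Reactants: 16 4-{6-[2,4-bis(benzyloxy)-5-methoxyphenyl]-4-oxo-4H-pyran-3-yl}-4-hydroxy-2,3-dimethoxycyclobut-2-en-1-one
Product: 19 2-[2,4-bis(benzyloxy)-5-methoxyphenyl]-5,8-dihydroxy-6,7-dimethoxy-4H-chromen-4-one, via dienylketene 17 (not isolated), via 8aH-chromene-4,8-dione 18 (not isolated)
Conditions: degassed p-xylene (0.01 M), 130 °C, Ar
Reagents that add atoms: none
Why: Heat should open the C1–C4 bond of the cyclobutenone in a conrotatory 4π process in which the donor hydroxyl turns outward, so that dienylketene 17 has the pyranonyl group cis to the ketene-bearing carbon. A 6π electrocyclization over the ketene C=C, the central C=C and the pyranone C2=C3 bond then joins the ketene carbon to the pyranone CH carbon; this single closure forms the C8–C8a bond and the six-membered ring A as dienone 18, and the shift of H8a to oxygen aromatizes it to hydroquinone 19. The closest known reaction is the Moore rearrangement of 4-aryl- and 4-alkenyl-4-hydroxycyclobutenones to hydroquinones, here with the C2=C3 bond of a 4-pyranone in the alkenyl role. No stereocentre is set, because the carbinol carbon of 16 and C8a of 18 both end as sp2 carbons. The step needs outward torquoselectivity of the hydroxyl and ring closure faster than ketene capture; the first follows from the donor character of OH, the second from high dilution in a degassed non-nucleophilic solvent, and there is no regiochemical choice because the other neighbour of the pyranone C3 is the carbonyl carbon C4.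

**Step 10**
Reactants: 19 2-[2,4-bis(benzyloxy)-5-methoxyphenyl]-5,8-dihydroxy-6,7-dimethoxy-4H-chromen-4-one (crude, kept under argon)
Product: 20 2-[2,4-bis(benzyloxy)-5-methoxyphenyl]-5,6,7,8-tetramethoxy-4H-chromen-4-one
Conditions: Me2SO4 (excess), K2CO3, acetone, reflux, Ar
Reagents that add atoms: dimethyl sulfate, COS(=O)(=O)OC
Why: Williamson O-methylation of both phenols; the chelated 5-OH reacts more slowly but should be methylated at reflux with excess reagent, and exclusion of air prevents oxidation to the 5,8-quinone.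

**Step 11**
Reactants: 20 2-[2,4-bis(benzyloxy)-5-methoxyphenyl]-5,6,7,8-tetramethoxy-4H-chromen-4-one
Product: 21 2-(2,4-dihydroxy-5-methoxyphenyl)-5,6,7,8-tetramethoxy-4H-chromen-4-one (CNP0237834.0)
Conditions: H2 (1 atm), 10% Pd/C, EtOAc–MeOH, rt
Reagents that add atoms: none
Why: Hydrogenolysis of the two aryl benzyl ethers over palladium at atmospheric pressure should leave the chromone C2=C3 bond and the five methyl ethers untouched.

**Compound list**
1 | isovanillin (3-hydroxy-4-methoxybenzaldehyde) | COc1ccc(C=O)cc1O | starting material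
2 | benzyl bromide | BrCc1ccccc1 | starting material
3 | 3-(benzyloxy)-4-methoxybenzaldehyde | COc1ccc(C=O)cc1OCc1ccccc1 | intermediate
4 | 3-(benzyloxy)-4-methoxyphenyl formate | COc1ccc(OC=O)cc1OCc1ccccc1 | intermediate
5 | 3-(benzyloxy)-4-methoxyphenol | COc1ccc(O)cc1OCc1ccccc1 | intermediate
6 | 2,4-bis(benzyloxy)-1-methoxybenzene | COc1ccc(OCc2ccccc2)cc1OCc1ccccc1 | intermediate
7 | N-[2,4-bis(benzyloxy)-5-methoxybenzylidene]-N-methylmethanaminium chloride | COc1cc(C=[N+](C)C)c(OCc2ccccc2)cc1OCc1ccccc1.[Cl-] | intermediate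
8 | 2,4-bis(benzyloxy)-5-methoxybenzaldehyde | COc1cc(C=O)c(OCc2ccccc2)cc1OCc1ccccc1 | intermediate
9 | Danishefsky's diene, (E)-1-methoxy-3-(trimethylsilyloxy)buta-1,3-diene | CO/C=C/C(=C)O[Si](C)(C)C | starting material
10 | 2-[2,4-bis(benzyloxy)-5-methoxyphenyl]-6-methoxy-4-(trimethylsilyloxy)-3,6-dihydro-2H-pyran (racemic, diastereomer mixture) | COC1C=C(O[Si](C)(C)C)CC(c2cc(OC)c(OCc3ccccc3)cc2OCc2ccccc2)O1 | intermediate
11 | 2-[2,4-bis(benzyloxy)-5-methoxyphenyl]-2,3-dihydro-4H-pyran-4-one (racemic) | COc1cc(C2CC(=O)C=CO2)c(OCc2ccccc2)cc1OCc1ccccc1 | intermediate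
12 | 2-[2,4-bis(benzyloxy)-5-methoxyphenyl]-5-iodo-2,3-dihydro-4H-pyran-4-one (racemic) | COc1cc(C2CC(=O)C(I)=CO2)c(OCc2ccccc2)cc1OCc1ccccc1 | intermediate
13 | 2-[2,4-bis(benzyloxy)-5-methoxyphenyl]-5-iodo-4H-pyran-4-one | COc1cc(-c2cc(=O)c(I)co2)c(OCc2ccccc2)cc1OCc1ccccc1 | intermediate
14 | dimethyl squarate (3,4-dimethoxycyclobut-3-ene-1,2-dione) | COC1=C(OC)C(=O)C1=O | starting material
15 | {6-[2,4-bis(benzyloxy)-5-methoxyphenyl]-4-oxo-4H-pyran-3-yl}magnesium chloride (LiCl complex) | COc1cc(-c2cc(=O)c([Mg]Cl)co2)c(OCc2ccccc2)cc1OCc1ccccc1 | intermediate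
16 | 4-{6-[2,4-bis(benzyloxy)-5-methoxyphenyl]-4-oxo-4H-pyran-3-yl}-4-hydroxy-2,3-dimethoxycyclobut-2-en-1-one (racemic) | COC1=C(OC)C(O)(c2coc(-c3cc(OC)c(OCc4ccccc4)cc3OCc3ccccc3)cc2=O)C1=O | intermediate
17 | (Z)-4-{6-[2,4-bis(benzyloxy)-5-methoxyphenyl]-4-oxo-4H-pyran-3-yl}-4-hydroxy-2,3-dimethoxybuta-1,3-dien-1-one (dienylketene) | COC(=C=O)/C(OC)=C(/O)c1coc(-c2cc(OC)c(OCc3ccccc3)cc2OCc2ccccc2)cc1=O | intermediate
18 | 2-[2,4-bis(benzyloxy)-5-methoxyphenyl]-5-hydroxy-6,7-dimethoxy-8aH-chromene-4,8-dione (racemic) | COC1=C(OC)C(=O)C2OC(c3cc(OC)c(OCc4ccccc4)cc3OCc3ccccc3)=CC(=O)C2=C1O | intermediate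
19 | 2-[2,4-bis(benzyloxy)-5-methoxyphenyl]-5,8-dihydroxy-6,7-dimethoxy-4H-chromen-4-one | COc1c(OC)c(O)c2oc(-c3cc(OC)c(OCc4ccccc4)cc3OCc3ccccc3)cc(=O)c2c1O | intermediate
20 | 2-[2,4-bis(benzyloxy)-5-methoxyphenyl]-5,6,7,8-tetramethoxy-4H-chromen-4-one | COc1cc(-c2cc(=O)c3c(OC)c(OC)c(OC)c(OC)c3o2)c(OCc2ccccc2)cc1OCc1ccccc1 | intermediate
21 | 2-(2,4-dihydroxy-5-methoxyphenyl)-5,6,7,8-tetramethoxy-4H-chromen-4-one | COc1cc(-c2cc(=O)c3c(OC)c(OC)c(OC)c(OC)c3o2)c(O)cc1O | target

**Step count**
Total steps: 11. Longest linear sequence: 11 steps, from isovanillin; dimethyl squarate, Danishefsky's diene and benzyl bromide are bought.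

**Steps most likely to fail**

Step 9. The hydroxyl may turn inward on ring opening, so that the ketene lactonises to a butenolide, or closure onto the electron-poor pyranone C2 may be so slow that the ketene oligomerises. The fallback builds ring C on a ready-made ring A by classical flavone chemistry and has no pericyclic step. It sets out from aldehyde 8. Claisen–Schmidt condensation (KOH, EtOH, rt) with the purchasable A-ring ketone 1-(2-hydroxy-3,4,5,6-tetramethoxyphenyl)ethan-1-one F1 should give (E)-3-[2,4-bis(benzyloxy)-5-methoxyphenyl]-1-(2-hydroxy-3,4,5,6-tetramethoxyphenyl)prop-2-en-1-one F2. Oxidative cyclisation of this 2'-hydroxychalcone with catalytic iodine in DMSO at 130 °C should give flavone 20, where the route is rejoined before step 11.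

Step 8. The 3-magnesiated pyranone may open by β-elimination of its enolate-type ring oxygen, or the exchange reagent may add to C2 of the pyranone before the squarate captures the carbanion. The fallback moves the metalation one oxidation level down, where the ring oxygen is a poor alkoxide leaving group, and dehydrogenates late. It sets out from iodide 12.
- Exchange with iPrMgCl·LiCl (THF, −78 °C) and addition to 14 should give 4-{2-[2,4-bis(benzyloxy)-5-methoxyphenyl]-4-oxo-3,4-dihydro-2H-pyran-5-yl}-4-hydroxy-2,3-dimethoxycyclobut-2-en-1-one F3.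
- Heating F3 in degassed toluene (the 4-alkenyl case of the same ring expansion) should give 2-[2,4-bis(benzyloxy)-5-methoxyphenyl]-5,8-dihydroxy-6,7-dimethoxy-2,3-dihydro-4H-chromen-4-one F4.
- One equivalent of MeI with K2CO3 in acetone at rt under argon should methylate only the non-chelated 8-OH, giving 2-[2,4-bis(benzyloxy)-5-methoxyphenyl]-5-hydroxy-6,7,8-trimethoxy-2,3-dihydro-4H-chromen-4-one F5.
- Catalytic iodine in DMSO at 120 °C should dehydrogenate this flavanone to 2-[2,4-bis(benzyloxy)-5-methoxyphenyl]-5-hydroxy-6,7,8-trimethoxy-4H-chromen-4-one F6.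
- Me2SO4 and K2CO3 in refluxing acetone should methylate the 5-OH and give 20, where the route is rejoined.

Step 7. DDQ may oxidise the trialkoxyaryl ring by electron transfer or cause loss of iodine instead of abstracting the C2 hydride, or conversion may stall. The fallback replaces hydride abstraction by enolate selenenylation and syn-elimination. It sets out from 12. The kinetic C3 enolate (LiHMDS, THF, −78 °C) and PhSeCl should give 2-[2,4-bis(benzyloxy)-5-methoxyphenyl]-5-iodo-3-(phenylselanyl)-2,3-dihydro-4H-pyran-4-one F7, with selenium trans to the aryl group. Oxidation with H2O2 (CH2Cl2, pyridine, 0 °C → rt) and syn-elimination of the selenoxide toward C2–H should give 13, where the route is rejoined.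

**Further compounds**
F1 | step 9 | 1-(2-hydroxy-3,4,5,6-tetramethoxyphenyl)ethan-1-one | CC(=O)c1c(O)c(OC)c(OC)c(OC)c1OC
F2 | step 9 | (E)-3-[2,4-bis(benzyloxy)-5-methoxyphenyl]-1-(2-hydroxy-3,4,5,6-tetramethoxyphenyl)prop-2-en-1-one | COc1cc(/C=C/C(=O)c2c(O)c(OC)c(OC)c(OC)c2OC)c(OCc2ccccc2)cc1OCc1ccccc1
F3 | step 8 | 4-{2-[2,4-bis(benzyloxy)-5-methoxyphenyl]-4-oxo-3,4-dihydro-2H-pyran-5-yl}-4-hydroxy-2,3-dimethoxycyclobut-2-en-1-one (racemic, diastereomer mixture) | COC1=C(OC)C(O)(C2=COC(c3cc(OC)c(OCc4ccccc4)cc3OCc3ccccc3)CC2=O)C1=O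
F4 | step 8 | 2-[2,4-bis(benzyloxy)-5-methoxyphenyl]-5,8-dihydroxy-6,7-dimethoxy-2,3-dihydro-4H-chromen-4-one (racemic) | COc1c(OC)c(O)c2c(c1O)C(=O)CC(c1cc(OC)c(OCc3ccccc3)cc1OCc1ccccc1)O2
F5 | step 8 | 2-[2,4-bis(benzyloxy)-5-methoxyphenyl]-5-hydroxy-6,7,8-trimethoxy-2,3-dihydro-4H-chromen-4-one (racemic) | COc1c(OC)c(OC)c2c(c1O)C(=O)CC(c1cc(OC)c(OCc3ccccc3)cc1OCc1ccccc1)O2
F6 | step 8 | 2-[2,4-bis(benzyloxy)-5-methoxyphenyl]-5-hydroxy-6,7,8-trimethoxy-4H-chromen-4-one | COc1c(OC)c(OC)c2oc(-c3cc(OC)c(OCc4ccccc4)cc3OCc3ccccc3)cc(=O)c2c1O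
F7 | step 7 | 2-[2,4-bis(benzyloxy)-5-methoxyphenyl]-5-iodo-3-(phenylselanyl)-2,3-dihydro-4H-pyran-4-one (racemic, trans) | COc1cc(C2OC=C(I)C(=O)C2[Se]c2ccccc2)c(OCc2ccccc2)cc1OCc1ccccc1
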